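**Target:** (−)-epicatechin 3-O-vanillate, i.e. (2R,3R)-2-(3,4-dihydroxyphenyl)-5,7-dihydroxychroman-3-yl 4-hydroxy-3-methoxybenzoate (2,3-cis).

**Assumption:** (−)-epicatechin (2R,3R, bulk natural-product grade) and 4-(benzyloxy)-3-methoxybenzoic acid are bought.

## Retrosynthetic overview

1. 7 ⇐ 6 by hydrogenolysis of the single O-benzyl group.
2. 6 ⇐ 3 + 4: the ester C–O bond at O3 is the key disconnection, made by site-selective acyl transfer to unprotected (−)-epicatechin (new method).
3. 3 ⇐ 1 + benzotriazole (acyl C–N bond).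
4. No ring is formed and no C–C bond is made: rings A, C and B and both stereocentres (2R,3R) come intact from 4, and the vanilloyl arene comes from 1.

## Route

**Step 1**
Reactants: 1 4-(benzyloxy)-3-methoxybenzoic acid
Product: 3 1-[4-(benzyloxy)-3-methoxybenzoyl]-1H-benzotriazole, via mixed carboxylic–sulfinic anhydride 2 (not isolated)
Conditions: SOCl2 (1.05 equiv), 1H-benzotriazole (4 equiv), CH2Cl2, 20 °C, 3 h; filter, wash with aq. Na2CO3, recrystallise
Reagents that add atoms: 1H-benzotriazole, c1ccc2[nH]nnc2c1
Why: Katritzky N-acylbenzotriazole synthesis: SOCl2 and excess benzotriazole give 1,1'-sulfinylbis(benzotriazole), which converts acid 1 into mixed anhydride 2 that collapses with loss of SO2 to the crystalline, weighable acyl azole 3; the aryl benzyl ether is inert and no stereocentre is involved.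

**Step 2**
Reactants: 3 1-[4-(benzyloxy)-3-methoxybenzoyl]-1H-benzotriazole (1.0 equiv); 4 (−)-epicatechin (1.0 equiv)
Product: 6 (2R,3R)-2-(3,4-dihydroxyphenyl)-5,7-dihydroxychroman-3-yl 4-(benzyloxy)-3-methoxybenzoate, via acylpyridinium benzotriazolide 5 (not isolated)
Conditions: DMAP (20 mol%), dry degassed THF (0.1 M), argon, 40 °C, 36 h (HPLC control)
Reagents that add atoms: none
Why: Proposed new method: error-correcting, thermodynamically funnelled O-acylation of an unprotected polyphenolic alcohol, in which DMAP opens 3 to acylpyridinium benzotriazolide 5 that acylates O3 with benzotriazolide as general base; any aryl ester that may form at one of the four phenols is itself an active ester that DMAP and benzotriazolide re-open, whereas the alkyl ester at O3 is an estimated 4–5 kcal/mol more stable and is not re-opened, so with one equivalent of donor the acyl group drains to the only aliphatic hydroxyl; the C3–O bond is never broken, so (2R,3R) is retained, and no base strong enough to make the 4'-phenoxide (the C2-epimerisation channel) is present; the closest known reaction types are Steglich-type DMAP acyl transfer, O-acylation with N-acylbenzotriazoles and DMAP- or imidazole-catalysed transesterification of aryl active esters.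

**Step 3**
Reactants: 6 (2R,3R)-2-(3,4-dihydroxyphenyl)-5,7-dihydroxychroman-3-yl 4-(benzyloxy)-3-methoxybenzoate
Product: 7 (2R,3R)-2-(3,4-dihydroxyphenyl)-5,7-dihydroxychroman-3-yl 4-hydroxy-3-methoxybenzoate
Conditions: H2 (1 atm), 10% Pd/C, THF/MeOH 1:1, 20 °C, 3 h; filter through Celite, evaporate
Reagents that add atoms: none
Why: Heterogeneous catalytic hydrogenolysis of the single aryl benzyl ether, the usual last step of catechin-ester syntheses, leaves the aryl ester, the cyclic O1–C2 ether of ring C, the free phenols and both stereocentres untouched at 20 °C and 1 atm.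

## Compound list

1 | 4-(benzyloxy)-3-methoxybenzoic acid (O-benzylvanillic acid) | COc1cc(C(=O)O)ccc1OCc1ccccc1 | starting material
2 | 4-(benzyloxy)-3-methoxybenzoic 1H-benzotriazole-1-sulfinic anhydride (sulfur centre racemic, not isolated) | COc1cc(C(=O)OS(=O)n2nnc3ccccc32)ccc1OCc1ccccc1 | intermediate
3 | 1-[4-(benzyloxy)-3-methoxybenzoyl]-1H-benzotriazole | COc1cc(C(=O)n2nnc3ccccc32)ccc1OCc1ccccc1 | intermediate
4 | (−)-epicatechin, (2R,3R)-2-(3,4-dihydroxyphenyl)chromane-3,5,7-triol | O[C@@H]1Cc2c(O)cc(O)cc2O[C@@H]1c1ccc(O)c(O)c1 | starting material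
5 | 1-[4-(benzyloxy)-3-methoxybenzoyl]-4-(dimethylamino)pyridinium benzotriazolide (not isolated) | COc1cc(C(=O)[n+]2ccc(N(C)C)cc2)ccc1OCc1ccccc1.c1ccc2[n-]nnc2c1 | intermediate
6 | (2R,3R)-2-(3,4-dihydroxyphenyl)-5,7-dihydroxychroman-3-yl 4-(benzyloxy)-3-methoxybenzoate | COc1cc(C(=O)O[C@@H]2Cc3c(O)cc(O)cc3O[C@@H]2c2ccc(O)c(O)c2)ccc1OCc1ccccc1 | intermediate
7 | (2R,3R)-2-(3,4-dihydroxyphenyl)-5,7-dihydroxychroman-3-yl 4-hydroxy-3-methoxybenzoate | COc1cc(C(=O)O[C@@H]2Cc3c(O)cc(O)cc3O[C@@H]2c2ccc(O)c(O)c2)ccc1O | target

## Step count and risks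

Total step count: 3. Longest linear sequence: 3 steps (1 → 3 → 6 → 7; 4 enters at step 2).

**Most likely to fail, first: step 2 (the proposed new method).** The risks are slow re-opening of phenolic esters, which would leave a regioisomer mixture, and C2 epimerisation on long heating. The fallback is known chemistry; it sets out from 4 and comes back at 7. The four phenols of 4 are benzylated (BnBr, K2CO3, DMF, 0 to 20 °C, argon) to 5,7,3',4'-tetra-O-benzyl-(−)-epicatechin F1. Its only free hydroxyl, O3, is esterified with acid 1 under Steglich conditions (DCC, DMAP, CH2Cl2, 20 °C) to (2R,3R)-5,7-bis(benzyloxy)-2-[3,4-bis(benzyloxy)phenyl]chroman-3-yl 4-(benzyloxy)-3-methoxybenzoate F2. Hydrogenolysis of all five benzyl ethers (H2, Pd(OH)2/C, THF/MeOH, 20 °C) then gives 7 directly, so 3 and 6 are by-passed.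

**Second: step 3.** The risk is poisoning of the palladium surface by traces of benzotriazole carried in 6, or slow hydrogenolysis. The fallback sets out from 4 and comes back at 7, and leaves the benzyl group out altogether. Commercial vanillic acid is converted (SOCl2, benzotriazole, THF, 20 °C) into 1-(4-hydroxy-3-methoxybenzoyl)-1H-benzotriazole F3, an isolable N-(hydroxyaroyl)benzotriazole. F3 is coupled with 4 under the conditions of step 2 and gives 7 in one operation with no deprotection. The donor's own phenol is then one more reversibly acylated site; this fallback relies on step 2 already having been shown to work.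

**Third: step 1.** The risk is incomplete activation, or hydrolysis of 3 during the basic wash. The fallback sets out from 1 and comes back at 3 by a two-stage acid chloride route instead of sulfinyl transfer. Acid 1 with (COCl)2 and catalytic DMF in CH2Cl2 at 20 °C gives 4-(benzyloxy)-3-methoxybenzoyl chloride F4. F4 then N-acylates benzotriazole (Et3N, CH2Cl2, 0 °C) to give 3.

## Further compounds

F1 | step 2 | (2R,3R)-5,7-bis(benzyloxy)-2-[3,4-bis(benzyloxy)phenyl]chroman-3-ol | O[C@@H]1Cc2c(OCc3ccccc3)cc(OCc3ccccc3)cc2O[C@@H]1c1ccc(OCc2ccccc2)c(OCc2ccccc2)c1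
F2 | step 2 | (2R,3R)-5,7-bis(benzyloxy)-2-[3,4-bis(benzyloxy)phenyl]chroman-3-yl 4-(benzyloxy)-3-methoxybenzoate | COc1cc(C(=O)O[C@@H]2Cc3c(OCc4ccccc4)cc(OCc4ccccc4)cc3O[C@@H]2c2ccc(OCc3ccccc3)c(OCc3ccccc3)c2)ccc1OCc1ccccc1
F3 | step 3 | 1-(4-hydroxy-3-methoxybenzoyl)-1H-benzotriazole | COc1cc(C(=O)n2nnc3ccccc32)ccc1O
F4 | step 1 | 4-(benzyloxy)-3-methoxybenzoyl chloride | COc1cc(C(Cl)=O)ccc1OCc1ccccc1
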